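The ratio I carried was how much faster X takes up L than E does; by chance, with 3 free sites on X against 4 on E, it is 0.750.

all flasks: E 0.77 M
- winter: L 0.42 equiv; run made earlier
- midnight: L 1.3 equiv; run made earlier
- oak: L 2.00 equiv; time 15 min
- elm: L 0.500 equiv; time 15 min

- winter (time / min: J / %, X / %): 0.667: 0.2, 7.1; 1.00: 0.1, 6.9; 1.50: 0, 9.2; 2.50: 0, 10.9; 5.00: 0, 10.2; 8.00: 0, 10.5
- midnight (time / min: J / %, X / %): 0.500: 0.5, 10.0; 1.33: 0, 10.0; 2.50: 0.3, 10.5; 4.00: 0.1, 10.0; 6.00: 0, 7.9; 8.00: 0.2, 9.6

(readings scatter by 0.5 percentage points)

1. which of these holds the largest part of the E at the end of oak (Z / J / E / D / X)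
2. which of these holds the largest part of the E at the end of elm (Z / J / E / D / X)
3. J at the end of elm, in percent of the E charged



With E + L alone, winter would hold 42.0% X. Adding X + L at the chance ratio lowers this to 30.1%, yet the plateau read 10.5%. Putting the remaining L into D leaves E at 73.7%. For two steps in a row, with e the fraction of E left, the fraction of X is e minus e to the power s, divided by s less one. From a first guess of 8.00, repeated substitution gave 6.82, the selectivity factor s, the rate constant of X + L over that of E + L.

Then I added the rest. The later midnight readings of X averaged 9.60%. At full uptake midnight would keep 30.2% E, and s would allow 5.18% X, less than that reading. Past the top of the X curve, that reading means 58.3% E and 56.8% of the L entering, so I took it that L had a second way out. With that share, oak gives E 39.8% against 53.4% D, any Z counted as D. Even at full uptake, elm keeps more E than D, 69.7% against 19.7%. Chance over 4 sites at full uptake puts J in elm at 0.0244%, against a scatter of 0.5 percentage points.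

The forecast named D for oak and E for elm, with 0.05% J, judging that “X is strongly disfavoured”.

    Z + L ⇌ Q + J (K = 0.120, k = 0.0173 M⁻¹ s⁻¹)
    E + L → Q + X (k = 0.00868 M⁻¹ s⁻¹)
    2 L → G (k = 0.00414 M⁻¹ s⁻¹)
    D + L → Q + Z (k = 0.00390 M⁻¹ s⁻¹)
    X + L → Q + D (k = 0.0569 M⁻¹ s⁻¹)

Elm ended at 73.6% E, 10.8% X, 14.7% D and 0% J, and oak at 44.3% D over 38.8% E. At 0.943 min in elm, E + L used L 1.6 times as fast as X + L, and s·cX/cE, the reverse of that ratio, stood at 1.00 at the end of elm. In the neighbour of elm with 0.200 equiv of L, that product is 0.680, and s with its 86.5% of E gives 8.47% X against the 8.63% it holds.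

Readings and results were computed from invented constants.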